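The benzophenone is cut between the ketone carbon and C1 of the guaiacyl ring (ring A). The key step exploits the free hydroxyl at C6 of the phloroglucinol-derived ring B, ortho to the carbonyl: in a salicylaldehyde precursor this phenoxide binds palladium and steers it into the formyl C–H bond, so the unprotected aldehyde and unprotected 4-iodo-2-methoxyphenol are joined directly at the ketone oxidation level in the last step. The ring B aldehyde, 4,6-dihydroxy-2-methoxy-3-prenylbenzaldehyde, is built from symmetric 2,4,6-trihydroxybenzaldehyde by C-prenylation, regioselective bis-MOM protection, methylation of the hydroxyl beside the prenyl group, then MOM removal.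

Key step: step 5

Remark: the target has no stereocentre and its only alkene carries two identical methyl groups, so it is achiral and no stereochemical control is needed. Ring B is numbered with C1 bearing the carbonyl, C2 OMe, C3 prenyl, C4 OH, C5 H and C6 OH; prenyl = 3-methylbut-2-en-1-yl.

Step 1
Reactants: 1 2,4,6-trihydroxybenzaldehyde; 2 prenyl bromide (1-bromo-3-methylbut-2-ene)
Product: 3 2,4,6-trihydroxy-3-(3-methylbut-2-en-1-yl)benzaldehyde
Conditions: 2 (1.0 equiv), DBU (1.1 equiv), THF, 0 °C to rt
Reagents that add atoms: none
Why: C-prenylation of an acylphloroglucinol: the delocalised phenoxide of 1 attacks the soft allylic bromide through carbon (SN2), and because C3 and C5 of 1 are equivalent by symmetry only one mono-C-prenyl isomer can form, with one equivalent of 2 limiting bis-prenylation.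

Step 2
Reactants: 3 2,4,6-trihydroxy-3-(3-methylbut-2-en-1-yl)benzaldehyde
Product: 5 2-hydroxy-4,6-bis(methoxymethoxy)-3-(3-methylbut-2-en-1-yl)benzaldehyde, via 4-O-MOM monoether 4 (not isolated)
Conditions: MOMCl (2.2 equiv), i-Pr2NEt (3 equiv), CH2Cl2, 0 °C to rt
Reagents that add atoms: chloromethyl methyl ether (MOMCl), COCCl
Why: Regioselective Williamson-type MOM etherification: the non-chelated, most acidic 4-OH reacts first and, of the two hydrogen-bonded ortho hydroxyls, the 6-OH flanked only by C5–H should react before the 2-OH, which is shielded by the prenyl group and held in the O–H···O=C chelate.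

Step 3
Reactants: 5 2-hydroxy-4,6-bis(methoxymethoxy)-3-(3-methylbut-2-en-1-yl)benzaldehyde
Product: 6 2-methoxy-4,6-bis(methoxymethoxy)-3-(3-methylbut-2-en-1-yl)benzaldehyde
Conditions: MeI (3 equiv), K2CO3 (3 equiv), DMF, rt to 40 °C
Reagents that add atoms: iodomethane, CI
Why: Williamson methylation: K2CO3 in DMF deprotonates the remaining chelated 2-OH and the phenoxide is methylated by MeI, while the MOM ethers, the aldehyde and the prenyl group are inert to these conditions.

Step 4
Reactants: 6 2-methoxy-4,6-bis(methoxymethoxy)-3-(3-methylbut-2-en-1-yl)benzaldehyde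
Product: 7 4,6-dihydroxy-2-methoxy-3-(3-methylbut-2-en-1-yl)benzaldehyde
Conditions: 3 M aq. HCl (cat.), MeOH, rt; aqueous work-up
Reagents that add atoms: none
Why: Acid-catalysed acetal exchange (MOM cleavage) with methanol as acceptor: both aryl MOM ethers are transferred to the solvent as dimethoxymethane at room temperature, mild conditions under which ortho-prenylphenols of this type should not cyclise to chromans.

Step 5
Reactants: 7 4,6-dihydroxy-2-methoxy-3-(3-methylbut-2-en-1-yl)benzaldehyde; 8 4-iodo-2-methoxyphenol
Product: 9 (4,6-dihydroxy-2-methoxy-3-(3-methylbut-2-en-1-yl)phenyl)(4-hydroxy-3-methoxyphenyl)methanone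
Conditions: PdCl2 (5 mol %), LiCl (20 mol %), Na2CO3 (3 equiv), DMF, 100 °C, N2
Reagents that add atoms: none
Why: Oxidative addition of Pd(0) to the C–I bond of 8 gives an arylpalladium(II) iodide that exchanges iodide for the C6 phenoxide of 7; the bound phenoxide holds palladium beside the formyl C–H, which is cleaved to an aryl(acyl)palladium species within a transient five-membered oxapalladacycle, and C–C reductive elimination forms the diaryl ketone and returns Pd(0). The closest known reaction type is the palladium-catalysed, chelation-assisted coupling of salicylaldehydes with aryl iodides to 2-hydroxybenzophenones under phosphine-free PdCl2/LiCl/Na2CO3 conditions in DMF. No ring of the product is closed and no stereocentre is created. The step needs chemoselectivity for the formyl C–H over Heck-type reaction at the prenyl alkene, over O- or C-arylation of the three phenols and over decarbonylation; the ortho-phenoxide chelate, the low reactivity of a trisubstituted alkene toward carbopalladation and the ligand-free conditions at 100 °C should secure it. Only the C6 hydroxyl of 7 is ortho to the formyl group (C2 carries the methyl ether), so only one directing mode exists.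

Compound list
1 | 2,4,6-trihydroxybenzaldehyde | O=Cc1c(O)cc(O)cc1O | starting material
2 | prenyl bromide (1-bromo-3-methylbut-2-ene) | CC(C)=CCBr | starting material
3 | 2,4,6-trihydroxy-3-(3-methylbut-2-en-1-yl)benzaldehyde | O=Cc1c(O)cc(O)c(CC=C(C)C)c1O | intermediate
4 | 2,6-dihydroxy-4-(methoxymethoxy)-3-(3-methylbut-2-en-1-yl)benzaldehyde (4-O-MOM monoether, not isolated) | O=Cc1c(O)cc(OCOC)c(CC=C(C)C)c1O | intermediate
5 | 2-hydroxy-4,6-bis(methoxymethoxy)-3-(3-methylbut-2-en-1-yl)benzaldehyde | O=Cc1c(OCOC)cc(OCOC)c(CC=C(C)C)c1O | intermediate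
6 | 2-methoxy-4,6-bis(methoxymethoxy)-3-(3-methylbut-2-en-1-yl)benzaldehyde | O=Cc1c(OCOC)cc(OCOC)c(CC=C(C)C)c1OC | intermediate
7 | 4,6-dihydroxy-2-methoxy-3-(3-methylbut-2-en-1-yl)benzaldehyde | O=Cc1c(O)cc(O)c(CC=C(C)C)c1OC | intermediate
8 | 4-iodo-2-methoxyphenol | COc1cc(I)ccc1O | starting material
9 | (4,6-dihydroxy-2-methoxy-3-(3-methylbut-2-en-1-yl)phenyl)(4-hydroxy-3-methoxyphenyl)methanone | COc1cc(C(=O)c2c(O)cc(O)c(CC=C(C)C)c2OC)ccc1O | target

Total step count: 5
Longest linear sequence: 5 steps (1 → 3 → 5 → 6 → 7 → 9)

Steps most likely to fail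

1. Step 5 (key step). The arylpalladium intermediate may be diverted into Heck-type or oxypalladation chemistry at the prenyl alkene beside the free C4 hydroxyl, or the electron-rich phenoxides may slow oxidative addition, so that formyl C–H arylation stalls. The fallback sets out from 6 (with 8 as the aryl source) and comes back at 9, forming the same bond by carbonyl addition. Compound 8 is protected with MOMCl/i-Pr2NEt as 4-iodo-2-methoxy-1-(methoxymethoxy)benzene F1. Iodine–magnesium exchange with i-PrMgCl·LiCl in THF at −20 °C and addition of the aryl Grignard reagent to aldehyde 6 should give the racemic diaryl carbinol [2-methoxy-4,6-bis(methoxymethoxy)-3-prenylphenyl][3-methoxy-4-(methoxymethoxy)phenyl]methanol F2. Oxidation with MnO2 in CH2Cl2 (or Dess–Martin periodinane) should give the tris-MOM benzophenone F3, and HCl in MeOH at rt should then remove the three MOM groups to give 9.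

2. Step 2. The second MOM group may go onto the hydroxyl beside the prenyl group, or a third may be installed, leaving the wrong hydroxyl free for methylation. The fallback sets out from 1 and comes back at 5; it reverses the order so that the hydroxyl that must stay free delivers the prenyl group itself, which also bypasses step 1. Compound 1, whose two ortho hydroxyls are equivalent, is bis-protected (MOMCl, i-Pr2NEt) to 2-hydroxy-4,6-bis(methoxymethoxy)benzaldehyde F4. Pd(PPh3)4-catalysed O-allylation with tert-butyl 2-methylbut-3-en-2-yl carbonate in THF at 0 °C should give the 1,1-dimethylallyl ether 4,6-bis(methoxymethoxy)-2-[(2-methylbut-3-en-2-yl)oxy]benzaldehyde F5. Aromatic Claisen rearrangement (toluene, 110 °C) should move the allyl unit with inversion to C3, the only free ortho position, giving 5.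

3. Step 4. Acid may add the C4 hydroxyl across the prenyl alkene (chroman formation) or promote alkylation of the electron-rich ring by the cleaved methoxymethyl fragment during MOM removal. The fallback sets out from 3 and comes back at 7, using allyl ethers that are removed under neutral conditions. Allyl bromide (2.1 equiv) with K2CO3 in acetone should give 4,6-bis(allyloxy)-2-hydroxy-3-(3-methylbut-2-en-1-yl)benzaldehyde F6, by the same hydroxyl selectivity as in step 2. MeI/K2CO3 in DMF should give 4,6-bis(allyloxy)-2-methoxy-3-(3-methylbut-2-en-1-yl)benzaldehyde F7. Pd(PPh3)4 (cat.) with morpholine in THF at rt should then transfer both allyl groups to the amine and give 7.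

Further compounds
F1 | step 5 | 4-iodo-2-methoxy-1-(methoxymethoxy)benzene | COCOc1ccc(I)cc1OC
F2 | step 5 | racemic [2-methoxy-4,6-bis(methoxymethoxy)-3-(3-methylbut-2-en-1-yl)phenyl][3-methoxy-4-(methoxymethoxy)phenyl]methanol | COCOc1ccc(C(O)c2c(OCOC)cc(OCOC)c(CC=C(C)C)c2OC)cc1OC
F3 | step 5 | [2-methoxy-4,6-bis(methoxymethoxy)-3-(3-methylbut-2-en-1-yl)phenyl][3-methoxy-4-(methoxymethoxy)phenyl]methanone | COCOc1ccc(C(=O)c2c(OCOC)cc(OCOC)c(CC=C(C)C)c2OC)cc1OC
F4 | step 2 | 2-hydroxy-4,6-bis(methoxymethoxy)benzaldehyde | O=Cc1c(O)cc(OCOC)cc1OCOC
F5 | step 2 | 4,6-bis(methoxymethoxy)-2-[(2-methylbut-3-en-2-yl)oxy]benzaldehyde | O=Cc1c(OC(C)(C)C=C)cc(OCOC)cc1OCOC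
F6 | step 4 | 4,6-bis(allyloxy)-2-hydroxy-3-(3-methylbut-2-en-1-yl)benzaldehyde | O=Cc1c(OCC=C)cc(OCC=C)c(CC=C(C)C)c1O
F7 | step 4 | 4,6-bis(allyloxy)-2-methoxy-3-(3-methylbut-2-en-1-yl)benzaldehyde | O=Cc1c(OCC=C)cc(OCC=C)c(CC=C(C)C)c1OC
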